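**Plan**
1. Locants follow the target skeleton, tricyclo[5.4.0.0^{2,8}]undecane: C11 is the ring ketone, C3 and C5 the ester carbinols, C4 the CH2 between them, C6 the CMe2 carbon, and the cyclobutane is C1–C2–C8–C7.
2. Retrosynthesis: remove the two angelates; C11=O from C11=CH2; the anti-3,5-diol from the 3,5-dione, itself from the ketol; cut C4–C5 (aldol) to a bicyclo[3.1.1]heptane carrying acetyl on C2 and CMe2CHO on C7.
3. Then cut C6–C7 (ester-enolate aldol through a temporary seven-membered lactone hung on the C3 oxygen, followed by radical removal of the C7 oxygen); then cut C1–C2 and C7–C8 together (intramolecular vinylketene–alkene [2+2]) to an acyclic dienoic acid.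
4. Forward: chain assembly, then cyclobutane plus six-membered ring in one [2+2], then the temporary lactone (C6–C7), then the seven-membered carbocycle by C4–C5 closure, then diol, ketone and esters.
5. Enabling feature: the cyclobutane C1–C2–C8–C7 holds the C2 and C7 substituents 1,3-syn-diaxial on the face opposite the C9–C11 bridge, so C4 and C5 lie about 3 Å apart, and C4 is the only enolizable carbon.
6. Stereochemistry: C9 from an Evans alkylation; C1, C2 and C8 relayed from C9 in the [2+2] (A1,3 strain, E-alkene geometry); C7 fixed by the lactone bridge; C3 and C5 by (S)-CBS catalyst control.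

Key step: step 12

Remark: the carbinol made in step 4 is a helper centre that anchors the tether and is oxidized in step 11. The C5 carbinol formed in step 12 is deliberately erased in step 13, because the two faces of the seven-membered ring differ only through remote groups. The final esterification acylates two hydroxyls, so it takes up two molecules of angelic acid.

Step 1
Reactants: 1 (S)-4-benzyl-3-propanoyl-1,3-oxazolidin-2-one; 2 3-bromoprop-1-yne
Product: 3 (S)-4-benzyl-3-[(2R)-2-methylpent-4-ynoyl]-1,3-oxazolidin-2-one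
Conditions: NaHMDS, THF, −78 °C; then 2, −78 to −40 °C
Reagents that add atoms: none
Why: Evans asymmetric alkylation, in which the chelated Z-sodium enolate is propargylated on the face opposite the benzyl group, setting the (R) methyl-bearing centre that becomes C9.

Step 2
Reactants: 3 (S)-4-benzyl-3-[(2R)-2-methylpent-4-ynoyl]-1,3-oxazolidin-2-one
Product: 4 (2R)-2-methylpent-4-yn-1-ol
Conditions: LiBH4, MeOH (1 equiv), Et2O, 0 °C
Reagents that add atoms: none
Why: Reductive cleavage of the N-acyl oxazolidinone by LiBH4 should give the primary alcohol without touching the alkyne or the stereocentre, and returns the auxiliary.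

Step 3
Reactants: 4 (2R)-2-methylpent-4-yn-1-ol; 5 3-(triphenyl-λ5-phosphanylidene)butan-2-one
Product: 7 (3E,5R)-3,5-dimethyloct-3-en-7-yn-2-one, via aldehyde 6 (not isolated)
Conditions: Dess–Martin periodinane, CH2Cl2, 0 °C to rt; then 5, CH2Cl2, 40 °C
Reagents that add atoms: none
Why: Dess–Martin oxidation followed in the same flask by Wittig olefination with the stabilized α-methyl ylide should give the (E)-trisubstituted enone, and telescoping avoids isolating the volatile, epimerizable α-methyl aldehyde.

Step 4
Reactants: 7 (3E,5R)-3,5-dimethyloct-3-en-7-yn-2-one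
Product: 8 (2R,3E,5R)-3,5-dimethyloct-3-en-7-yn-2-ol
Conditions: (S)-Me-CBS (20 mol%), catecholborane, toluene, −78 °C
Reagents that add atoms: none
Why: Corey–Bakshi–Shibata reduction (alkenyl as the large group, catecholborane sparing the alkyne) should give one (2R) allylic alcohol, so that all intermediates up to step 11 are single diastereomers.

Step 5
Reactants: 8 (2R,3E,5R)-3,5-dimethyloct-3-en-7-yn-2-ol
Product: 10 (2E,5R,6E,8R)-8-hydroxy-3,5,7-trimethylnona-2,6-dienoic acid, via alkenylalane 9 (not isolated)
Conditions: Me3Al (3.5 equiv), Cp2ZrCl2 (0.5 equiv), CH2Cl2, 0 °C to rt; then n-BuLi, THF, −78 °C; CO2; aq. HCl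
Reagents that add atoms: trimethylaluminium C[Al](C)C; carbon dioxide O=C=O
Why: Negishi zirconium-catalysed syn-carboalumination of the terminal alkyne (the hydroxyl is carried as its aluminium alkoxide) followed by carboxylation of the alkenyl alanate should give the (2E)-3-methyl-2-enoic acid with the methyl cis to the carboxyl, the geometry needed for vinylketene formation; the CO2 carbon becomes C7.

Step 6
Reactants: 10 (2E,5R,6E,8R)-8-hydroxy-3,5,7-trimethylnona-2,6-dienoic acid; 11 2-methylpropanoic anhydride
Product: 12 (2E,5R,6E,8R)-3,5,7-trimethyl-8-[(2-methylpropanoyl)oxy]nona-2,6-dienoic acid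
Conditions: Et3N, DMAP (cat.), CH2Cl2, rt; then pyridine/H2O
Reagents that add atoms: none
Why: DMAP-catalysed acylation of the secondary allylic alcohol installs the isobutyrate that later supplies C6, its two methyls and C5 and acts as the tether; the mixed anhydride formed at the acid is hydrolysed in the aqueous stage.

Step 7
Reactants: 12 (2E,5R,6E,8R)-3,5,7-trimethyl-8-[(2-methylpropanoyl)oxy]nona-2,6-dienoic acid
Product: 15 (1R)-1-[2,7-dimethyl-4-methylidene-6-oxobicyclo[3.1.1]heptan-7-yl]ethyl 2-methylpropanoate, via acid chloride 13 (not isolated), via vinylketene 14 (not isolated)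
Conditions: (COCl)2, benzene, rt; evaporate; slow addition to Et3N, toluene, 110 °C (0.01 M)
Reagents that add atoms: none
Why: Intramolecular vinylketene–alkene [2+2] cycloaddition (Snider type), in which dehydrochlorination at the methyl cis to COCl gives the vinylketene, whose carbonyl carbon (C7) bonds to the alkene CH (C8) and whose α-carbon (C1) bonds to the fully substituted alkene carbon (C2) to give the bicyclo[3.1.1]heptan-6-one; suprafacial addition to the E-alkene places the C2 methyl syn to the three-carbon bridge and the side chain on the carbonyl-bridge face, and A1,3 strain between the C2 methyl and the C9 substituents makes the tether add anti to the C9 methyl.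

Step 8
Reactants: 15 (1R)-1-[2,7-dimethyl-4-methylidene-6-oxobicyclo[3.1.1]heptan-7-yl]ethyl 2-methylpropanoate
Product: 17 methyl (3R)-2,3,6,6,9-pentamethyl-11-methylidene-5-oxo-4-oxatricyclo[5.4.0.0^{2,8}]undecan-7-yl oxalate, via lithium aldolate 16 (not isolated)
Conditions: LDA, THF, −78 °C; then ClC(O)CO2Me, −78 to 0 °C
Reagents that add atoms: methyl chlorooxoacetate COC(=O)C(Cl)=O
Why: Intramolecular ester-enolate aldol addition to the strained, non-enolizable cyclobutanone, in which the tether can reach only the carbonyl face syn to the C2 side chain, so C6 is delivered cis to it through a temporary seven-membered lactone, and the tertiary alkoxide is trapped in the same flask as the methyl oxalate.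

Step 9
Reactants: 17 methyl (3R)-2,3,6,6,9-pentamethyl-11-methylidene-5-oxo-4-oxatricyclo[5.4.0.0^{2,8}]undecan-7-yl oxalate
Product: 18 (3R)-2,3,6,6,9-pentamethyl-11-methylidene-4-oxatricyclo[5.4.0.0^{2,8}]undecan-5-one
Conditions: Bu3SnH, AIBN, toluene, 110 °C
Reagents that add atoms: none
Why: Dolan–MacMillan radical deoxygenation of a tert-alkyl methyl oxalate (no β-hydrogen is available for elimination), in which the tertiary cyclobutyl radical is held by the lactone bridge and can take hydrogen only on its outer face, giving C7–H with the C6 chain kept cis to the C2 chain.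

Step 10
Reactants: 18 (3R)-2,3,6,6,9-pentamethyl-11-methylidene-4-oxatricyclo[5.4.0.0^{2,8}]undecan-5-one
Product: 19 (1R)-1-[6-(1-hydroxy-2-methylpropan-2-yl)-2,7-dimethyl-4-methylidenebicyclo[3.1.1]heptan-7-yl]ethan-1-ol
Conditions: LiAlH4, THF, 0 °C to rt
Reagents that add atoms: none
Why: Hydride reduction of the lactone opens the temporary ring to the diol and leaves the methylidene untouched.

Step 11
Reactants: 19 (1R)-1-[6-(1-hydroxy-2-methylpropan-2-yl)-2,7-dimethyl-4-methylidenebicyclo[3.1.1]heptan-7-yl]ethan-1-ol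
Product: 20 2-[7-acetyl-2,7-dimethyl-4-methylidenebicyclo[3.1.1]heptan-6-yl]-2-methylpropanal
Conditions: (COCl)2, DMSO, CH2Cl2, −78 °C; then Et3N, −78 to 0 °C
Reagents that add atoms: none
Why: Swern oxidation converts both alcohols into alkoxysulfonium ions before base is added, so the keto aldehyde should form without the lactol-to-lactone path that a stepwise oxidant would open.

Step 12
Reactants: 20 2-[7-acetyl-2,7-dimethyl-4-methylidenebicyclo[3.1.1]heptan-6-yl]-2-methylpropanal
Product: 21 5-hydroxy-2,6,6,9-tetramethyl-11-methylidenetricyclo[5.4.0.0^{2,8}]undecan-3-one (C5 epimers)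
Conditions: KHMDS, THF, −78 °C; AcOH quench at −78 °C
Reagents that add atoms: none
Why: KHMDS removes a proton from the acetyl methyl (C4), the only acidic C–H in 20 (C2 and C6 are quaternary, the aldehyde has no α-hydrogen, and C11 is still a methylidene, so no cyclohexanone enolate can compete), and the potassium enolate adds to the C5 aldehyde to form the C4–C5 bond. The closest known reaction type is the base-mediated intramolecular aldol addition of a methyl ketone or acetate enolate to an α-quaternary aldehyde, as used in KHMDS macroaldolizations at −78 °C. The seven-membered ring closes in a 7-(enolendo)-exo-trig mode and completes the bicyclo[4.1.1]octane half of the tricycle. The cyclobutane makes this possible, because the acetyl on C2 and the CMe2CHO group on C7 both sit on the ring face opposite the C9–C11 bridge (1,3-syn-diaxial), which holds C4 and C5 about 3 Å apart and removes the entropic cost that normally disfavours seven-ring aldolization. The C5 carbinol is the only new stereocentre; the two aldehyde faces differ only through the remote C1 and C8 substituents, so no substrate element is relied on to control it, and it is erased in step 13 and reset under catalyst control in step 14. The step needs site-selective enolization and kinetic control against retro-aldol and dehydration, which the single enolizable position and the cold acidic quench should secure.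

Step 13
Reactants: 21 5-hydroxy-2,6,6,9-tetramethyl-11-methylidenetricyclo[5.4.0.0^{2,8}]undecan-3-one (C5 epimers)
Product: 22 2,6,6,9-tetramethyl-11-methylidenetricyclo[5.4.0.0^{2,8}]undecane-3,5-dione
Conditions: Dess–Martin periodinane, CH2Cl2, rt
Reagents that add atoms: none
Why: Dess–Martin oxidation of the β-hydroxy ketone converges both C5 epimers on one 1,3-diketone, which should stay largely in the diketo form in a seven-membered ring flanked by two quaternary carbons.

Step 14
Reactants: 22 2,6,6,9-tetramethyl-11-methylidenetricyclo[5.4.0.0^{2,8}]undecane-3,5-dione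
Product: 23 (3R,5R)-2,6,6,9-tetramethyl-11-methylidenetricyclo[5.4.0.0^{2,8}]undecane-3,5-diol
Conditions: (S)-Me-CBS (0.5 equiv), catecholborane (4 equiv), toluene, −40 to 0 °C
Reagents that add atoms: none
Why: Corey–Bakshi–Shibata reduction, in which each carbonyl lies between a quaternary carbon (large) and the C4 methylene (small), so the (S)-catalyst should deliver hydride to the same local face of both and give the (3R,5R) anti-diol by catalyst control where the substrate offers no bias; catecholborane leaves the methylidene alone.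

Step 15
Reactants: 23 (3R,5R)-2,6,6,9-tetramethyl-11-methylidenetricyclo[5.4.0.0^{2,8}]undecane-3,5-diol
Product: 25 (3R,5R)-3,5-dihydroxy-2,6,6,9-tetramethyltricyclo[5.4.0.0^{2,8}]undecan-11-one, via ozonide 24 (not isolated)
Conditions: O3, CH2Cl2, −78 °C; then Me2S, −78 °C to rt
Reagents that add atoms: ozone [O-][O+]=O
Why: Ozonolysis of the electron-rich 1,1-disubstituted alkene with reductive work-up should unmask the C11 ketone while the free alcohols are untouched; C1 is a bridgehead and cannot epimerize.

Step 16
Reactants: 25 (3R,5R)-3,5-dihydroxy-2,6,6,9-tetramethyltricyclo[5.4.0.0^{2,8}]undecan-11-one; 26 (2Z)-2-methylbut-2-enoic acid (angelic acid; two molecules are incorporated, one per hydroxyl)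
Product: 30 (1R,2R,3R,5R,7S,8S,9R)-2,6,6,9-tetramethyl-11-oxotricyclo[5.4.0.0^{2,8}]undecane-3,5-diyl bis[(2Z)-2-methylbut-2-enoate] (CNP0283599.1), via mixed anhydride 27 (not isolated), via 5-O-monoangelate 28 (not isolated), via 3-O-monoangelate 29 (not isolated)
Conditions: 26 (6 equiv), 2,4,6-trichlorobenzoyl chloride (6 equiv), Et3N (12 equiv), toluene, rt; then 25, toluene, 80 °C
Reagents that add atoms: (2Z)-2-methylbut-2-enoic acid, the second molecule of 26, C/C=C(/C)C(O)=O
Why: Yamaguchi-type mixed-anhydride esterification run without DMAP, the established way to acylate hindered secondary alcohols with angelic acid without Z-to-E isomerization to the tiglate, should acylate both carbinols in one flask with excess 27, one molecule of 27 being consumed per hydroxyl, so that the mono-angelates 28 and 29, formed in either order, converge on the bis-ester while the ketone does not interfere.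

**Compound list**
1 | (S)-4-benzyl-3-propanoyl-1,3-oxazolidin-2-one | CCC(=O)N1[C@@H](Cc2ccccc2)COC1=O | starting material
2 | 3-bromoprop-1-yne (propargyl bromide) | C#CCBr | starting material
3 | (S)-4-benzyl-3-[(2R)-2-methylpent-4-ynoyl]-1,3-oxazolidin-2-one | C#CC[C@@H](C)C(=O)N1[C@@H](Cc2ccccc2)COC1=O | intermediate
4 | (2R)-2-methylpent-4-yn-1-ol | C#CC[C@@H](C)CO | intermediate
5 | 3-(triphenyl-λ5-phosphanylidene)butan-2-one | CC(=O)C(C)=P(c1ccccc1)(c1ccccc1)c1ccccc1 | starting material
6 | (2R)-2-methylpent-4-ynal | C#CC[C@@H](C)C=O | intermediate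
7 | (3E,5R)-3,5-dimethyloct-3-en-7-yn-2-one | C#CC[C@@H](C)/C=C(\C)C(C)=O | intermediate
8 | (2R,3E,5R)-3,5-dimethyloct-3-en-7-yn-2-ol | C#CC[C@@H](C)/C=C(\C)[C@@H](C)O | intermediate
9 | (E)-alkenyl(dimethyl)alane of 8, as its dimethylaluminium alkoxide | C[Al](C)/C=C(\C)C[C@@H](C)/C=C(\C)[C@@H](C)O[Al](C)C | intermediate
10 | (2E,5R,6E,8R)-8-hydroxy-3,5,7-trimethylnona-2,6-dienoic acid | OC(=O)/C=C(\C)C[C@@H](C)/C=C(\C)[C@@H](C)O | intermediate
11 | 2-methylpropanoic anhydride | CC(C)C(=O)OC(=O)C(C)C | starting material
12 | (2E,5R,6E,8R)-3,5,7-trimethyl-8-[(2-methylpropanoyl)oxy]nona-2,6-dienoic acid | OC(=O)/C=C(\C)C[C@@H](C)/C=C(\C)[C@@H](C)OC(=O)C(C)C | intermediate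
13 | acid chloride of 12 | ClC(=O)/C=C(\C)C[C@@H](C)/C=C(\C)[C@@H](C)OC(=O)C(C)C | intermediate
14 | vinylketene from 13 (3-methylidene-1-oxo-1,6-diene) | O=C=CC(=C)C[C@@H](C)/C=C(\C)[C@@H](C)OC(=O)C(C)C | intermediate
15 | (1R)-1-[2,7-dimethyl-4-methylidene-6-oxobicyclo[3.1.1]heptan-7-yl]ethyl 2-methylpropanoate (7-methyl syn to the C2–C4 bridge, 2-methyl on the C6 side) | C[C@@H](OC(=O)C(C)C)[C@]1(C)[C@@H]2C(=O)[C@H]1C(=C)C[C@H]2C | intermediate
16 | lithium 7-alkoxide of the hydroxy lactone (aldolate) | O=C1O[C@H](C)[C@]2(C)[C@@H]3[C@@]([O-])([C@H]2C(=C)C[C@H]3C)C1(C)C.[Li+] | intermediate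
17 | methyl (3R)-2,3,6,6,9-pentamethyl-11-methylidene-5-oxo-4-oxatricyclo[5.4.0.0^{2,8}]undecan-7-yl oxalate | O=C1O[C@H](C)[C@]2(C)[C@@H]3[C@@](OC(=O)C(=O)OC)([C@H]2C(=C)C[C@H]3C)C1(C)C | intermediate
18 | (3R)-2,3,6,6,9-pentamethyl-11-methylidene-4-oxatricyclo[5.4.0.0^{2,8}]undecan-5-one | O=C1O[C@H](C)[C@]2(C)[C@@H]3[C@@H]([C@H]2C(=C)C[C@H]3C)C1(C)C | intermediate
19 | (1R)-1-[6-(1-hydroxy-2-methylpropan-2-yl)-2,7-dimethyl-4-methylidenebicyclo[3.1.1]heptan-7-yl]ethan-1-ol (both chains on the face opposite the C2–C4 bridge) | C[C@@H](O)[C@]1(C)[C@@H]2[C@@H]([C@H]1C(=C)C[C@H]2C)C(C)(C)CO | intermediate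
20 | 2-[7-acetyl-2,7-dimethyl-4-methylidenebicyclo[3.1.1]heptan-6-yl]-2-methylpropanal | CC(=O)[C@]1(C)[C@@H]2[C@@H]([C@H]1C(=C)C[C@H]2C)C(C)(C)C=O | intermediate
21 | 5-hydroxy-2,6,6,9-tetramethyl-11-methylidenetricyclo[5.4.0.0^{2,8}]undecan-3-one (C5 epimers; other centres as in the target) | OC1CC(=O)[C@]2(C)[C@@H]3[C@@H]([C@H]2C(=C)C[C@H]3C)C1(C)C | intermediate
22 | 2,6,6,9-tetramethyl-11-methylidenetricyclo[5.4.0.0^{2,8}]undecane-3,5-dione | O=C1CC(=O)[C@]2(C)[C@@H]3[C@@H]([C@H]2C(=C)C[C@H]3C)C1(C)C | intermediate
23 | (3R,5R)-2,6,6,9-tetramethyl-11-methylidenetricyclo[5.4.0.0^{2,8}]undecane-3,5-diol | O[C@@H]1C[C@@H](O)[C@]2(C)[C@@H]3[C@@H]([C@H]2C(=C)C[C@H]3C)C1(C)C | intermediate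
24 | spiro-1,2,4-trioxolane (ozonide) at C11 of 23 | O[C@@H]1C[C@@H](O)[C@]2(C)[C@@H]3[C@@H]([C@H]2C4(OCOO4)C[C@H]3C)C1(C)C | intermediate
25 | (3R,5R)-3,5-dihydroxy-2,6,6,9-tetramethyltricyclo[5.4.0.0^{2,8}]undecan-11-one | O[C@@H]1C[C@@H](O)[C@]2(C)[C@@H]3[C@@H]([C@H]2C(=O)C[C@H]3C)C1(C)C | intermediate
26 | (2Z)-2-methylbut-2-enoic acid (angelic acid) | C/C=C(/C)C(O)=O | starting material
27 | (2Z)-2-methylbut-2-enoic 2,4,6-trichlorobenzoic anhydride | C/C=C(/C)C(=O)OC(=O)c1c(Cl)cc(Cl)cc1Cl | intermediate
28 | (3R,5R)-3-hydroxy-2,6,6,9-tetramethyl-11-oxotricyclo[5.4.0.0^{2,8}]undecan-5-yl (2Z)-2-methylbut-2-enoate (5-O-monoangelate) | C/C=C(/C)C(=O)O[C@@H]1C[C@@H](O)[C@]2(C)[C@@H]3[C@@H]([C@H]2C(=O)C[C@H]3C)C1(C)C | intermediate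
29 | (3R,5R)-5-hydroxy-2,6,6,9-tetramethyl-11-oxotricyclo[5.4.0.0^{2,8}]undecan-3-yl (2Z)-2-methylbut-2-enoate (3-O-monoangelate) | O[C@@H]1C[C@@H](OC(=O)/C(C)=C\C)[C@]2(C)[C@@H]3[C@@H]([C@H]2C(=O)C[C@H]3C)C1(C)C | intermediate
30 | (1R,2R,3R,5R,7S,8S,9R)-2,6,6,9-tetramethyl-11-oxotricyclo[5.4.0.0^{2,8}]undecane-3,5-diyl bis[(2Z)-2-methylbut-2-enoate] | C/C=C(/C)C(=O)O[C@@H]1C[C@@H](OC(=O)/C(C)=C\C)[C@]2(C)[C@@H]3[C@@H]([C@H]2C(=O)C[C@H]3C)C1(C)C | target

**Totals**
Total step count: 16. Longest linear sequence: 16 steps (from 1; compounds 2, 5, 11 and 26 are commercial).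

**Steps most likely to fail**

Step 7. The vinylketene may be lost to oligomerization or to deprotonation at the wrong γ-position before it adds to the alkene, which the allylic acyloxy group makes less nucleophilic. Fallback, setting out from 12: oxalyl chloride and then pyrrolidine give the pyrrolidine amide F1. Tf2O and 2,4,6-collidine in refluxing 1,2-dichloroethane generate the more electrophilic vinylketeniminium ion, whose intramolecular [2+2] cycloaddition (Ghosez type) gives the cyclobutaniminium triflate F2. Aqueous NaHCO3 hydrolysis then returns to the route at 15.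

Step 8. The hindered ester enolate may fail to add, or the aldolate may revert by retro-aldol before it is trapped. Fallback, setting out from 15, uses a Reformatsky closure instead of the base aldol: K2CO3 in MeOH removes the isobutyrate to give the hydroxy ketone F3, and 2-bromo-2-methylpropanoyl bromide with pyridine gives the bromo ester F4. SmI2 in THF at −78 °C forms the samarium enolate at one defined site under neutral conditions, and the Sm(III)-templated intramolecular Reformatsky reaction gives the hydroxy lactone F5. Methyl chlorooxoacetate with DMAP then returns to the route at 17.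

Step 14. The two α-quaternary carbonyls may react too slowly with catecholborane, or catalyst control may be lost through a boron diketonate, giving incomplete reduction or syn/anti mixtures. Fallback, setting out from 21 and bypassing the dione: the C5 epimers are separated and the (5R)-ketol F6 is reduced with Me4NBH(OAc)3 in MeCN/AcOH at −20 °C (Evans–Saksena hydroxyl-directed anti reduction), which returns to the route at 23. The (5S)-epimer is re-equilibrated through the retro-aldol/aldol manifold with catalytic base and recycled.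

Further compounds
F1 | step 7 | 1-[(2E,5R,6E,8R)-3,5,7-trimethyl-8-(2-methylpropanoyloxy)nona-2,6-dienoyl]pyrrolidine | O=C(/C=C(\C)C[C@@H](C)/C=C(\C)[C@@H](C)OC(=O)C(C)C)N1CCCC1
F2 | step 7 | N-(bicyclo[3.1.1]heptan-6-ylidene)pyrrolidinium triflate corresponding to 15 | C[C@@H](OC(=O)C(C)C)[C@]1(C)[C@@H]2C(=[N+]3CCCC3)[C@H]1C(=C)C[C@H]2C.[O-]S(=O)(=O)C(F)(F)F
F3 | step 8 | 7-[(1R)-1-hydroxyethyl]-2,7-dimethyl-4-methylidenebicyclo[3.1.1]heptan-6-one | C[C@@H](O)[C@]1(C)[C@@H]2C(=O)[C@H]1C(=C)C[C@H]2C
F4 | step 8 | (1R)-1-[2,7-dimethyl-4-methylidene-6-oxobicyclo[3.1.1]heptan-7-yl]ethyl 2-bromo-2-methylpropanoate | C[C@@H](OC(=O)C(C)(C)Br)[C@]1(C)[C@@H]2C(=O)[C@H]1C(=C)C[C@H]2C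
F5 | step 8 | (3R)-7-hydroxy-2,3,6,6,9-pentamethyl-11-methylidene-4-oxatricyclo[5.4.0.0^{2,8}]undecan-5-one | O=C1O[C@H](C)[C@]2(C)[C@@H]3[C@@](O)([C@H]2C(=C)C[C@H]3C)C1(C)C
F6 | step 14 | (5R)-5-hydroxy-2,6,6,9-tetramethyl-11-methylidenetricyclo[5.4.0.0^{2,8}]undecan-3-one | O[C@@H]1CC(=O)[C@]2(C)[C@@H]3[C@@H]([C@H]2C(=C)C[C@H]3C)C1(C)C
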